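## Retrosynthetic overview

1. Target ⇐ (2S)-flavanone: the C3 hydroxyl goes in last by Rubottom oxidation, trans to the C2 aryl group, and all silyl groups come off in the same operation.
2. (2S)-Flavanone ⇐ 6-(1,1-dimethylallyl)chromone + 4-silyloxyphenylboronic acid (from 4-bromophenol): rhodium-catalysed asymmetric 1,4-arylation forms C2–C1′ and sets C2.
3. 6-(1,1-Dimethylallyl)chromone ⇐ 5-hydroxy-7-silyloxychromone + tert-prenyl carbonate (from 2-methylbut-3-en-2-ol): new palladium-catalysed, 5-OH-directed C6–H reverse prenylation.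
4. Chromone ⇐ zincated tris-O-protected phloroglucinol + (E)-3-ethoxyacryloyl chloride (from ethyl vinyl ether and oxalyl chloride): Negishi acylation, then acid closes ring C. The phloroglucinol comes from resorcinol by iridium-catalysed C–H borylation/oxidation.
5. Ring order: ring A (resorcinol) → ring C (pyranone) → ring B attached at C2 → C3 oxygenation.

Assumption: the (S)-bisphosphine in step 10 is taken to give the (2S)-flavanone (the facial sense known for rhodium–(S)-biaryl-bisphosphine additions to cyclic enones); if the product proves (2R), the (R)-ligand is used.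

## Route

Step 1
Reactants: 1 resorcinol (benzene-1,3-diol)
Product: 2 1,3-bis(methoxymethoxy)benzene
Conditions: NaH (2.4 equiv), MOMCl (2.3 equiv), DMF, 0 °C → rt
Reagents that add atoms: chloromethyl methyl ether (MOMCl), COCCl
Why: Williamson-type O-alkylation of the bis-phenoxide (MOM protection) gives acetal ethers that survive the borylation and later direct ortho-lithiation.

Step 2
Reactants: 2 1,3-bis(methoxymethoxy)benzene
Product: 4 3,5-bis(methoxymethoxy)phenol, via aryl pinacol boronate 3 (not isolated)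
Conditions: [Ir(OMe)(cod)]2 (1.5 mol%), 4,4′-di-tert-butyl-2,2′-bipyridine (3 mol%), B2pin2 (0.6 equiv), THF, 80 °C; then 30% H2O2, aq NaOH, 0 °C → rt
Reagents that add atoms: bis(pinacolato)diboron, CC1(C)OB(OC1(C)C)B1OC(C)(C)C(C)(C)O1 (boryl group, in 3 only); hydrogen peroxide, OO (the new phenol oxygen)
Why: Iridium-catalysed C–H borylation is sterically controlled, so only C5–H (the one C–H with no ortho substituent) reacts, and the C–B bond is then oxidised to C–O in the same pot.

Step 3
Reactants: 4 3,5-bis(methoxymethoxy)phenol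
Product: 5 [3,5-bis(methoxymethoxy)phenoxy]tri(propan-2-yl)silane
Conditions: NaH (1.2 equiv), i-Pr3SiCl (1.1 equiv), THF, 0 °C → rt
Reagents that add atoms: chlorotri(propan-2-yl)silane, CC(C)[Si](Cl)(C(C)C)C(C)C
Why: O-silylation of the phenoxide gives an aryl silyl ether that is acid-stable and non-directing, so the later lithiation goes between the two MOM ethers and the later acid step frees only those two oxygens.

Step 4
Reactants: 6 ethyl vinyl ether (ethoxyethene); 7 oxalyl chloride
Product: 9 (E)-3-ethoxyprop-2-enoyl chloride, via keto acid chloride 8 (not isolated)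
Conditions: neat, 7 (1.5 equiv), 0 °C → rt, 12 h; then 120 °C, 30 min; vacuum distillation
Reagents that add atoms: none
Why: Electrophilic acylation of the enol ether by oxalyl chloride followed by thermal decarbonylation of the α-keto acid chloride is the classical preparation of this three-carbon acylating agent.

Step 5
Reactants: 5 [3,5-bis(methoxymethoxy)phenoxy]tri(propan-2-yl)silane; 9 (E)-3-ethoxyprop-2-enoyl chloride
Product: 13 5-hydroxy-7-[(triisopropylsilyl)oxy]-4H-chromen-4-one, via aryllithium 10 (not isolated), via arylzinc chloride 11 (not isolated), via ethoxy enone 12 (not isolated)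
Conditions: n-BuLi (1.1 equiv), THF, 0 °C; ZnCl2 (1.2 equiv), 0 °C → rt; Pd(PPh3)4 (3 mol%), 9 (1.3 equiv), 0 °C → rt; then HCl (1.25 M in MeOH), 40 °C, same pot
Reagents that add atoms: n-butyllithium, [Li]CCCC (lithium, in 10 only); zinc chloride, Cl[Zn]Cl (zinc and chlorine, in 11 only)
Why: Directed ortho-metalation between the two MOM ethers, Li→Zn exchange and Negishi acylation (zerovalent palladium) give the β-ethoxy enone; acid then cleaves the two carbonyl-flanked MOM ethers and one phenol closes ring C by oxa-Michael addition–elimination of ethanol, the symmetric aryl group leaving no regiochemical choice.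

Step 6
Reactants: 14 2-methylbut-3-en-2-ol
Product: 15 tert-butyl 2-methylbut-3-en-2-yl carbonate
Conditions: n-BuLi (1.0 equiv), THF, 0 °C; Boc2O (1.05 equiv), 0 °C → rt
Reagents that add atoms: di-tert-butyl dicarbonate, CC(C)(C)OC(=O)OC(=O)OC(C)(C)C
Why: Acylation of the tertiary lithium alkoxide by Boc2O gives the allylic carbonate, which ionises readily on zerovalent palladium and releases its own base.

Step 7
Reactants: 13 5-hydroxy-7-[(triisopropylsilyl)oxy]-4H-chromen-4-one; 15 tert-butyl 2-methylbut-3-en-2-yl carbonate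
Product: 17 5-hydroxy-6-(2-methylbut-3-en-2-yl)-7-[(triisopropylsilyl)oxy]-4H-chromen-4-one, via dienone 16 (not isolated)
Conditions: Pd2(dba)3 (2.5 mol%), P(t-Bu)3 (5 mol%, Pd:P = 1:1), 15 (1.5 equiv), toluene, 50 °C
Reagents that add atoms: none
Why: Proposed new method: palladium-catalysed, chelate-directed decarboxylative C6–H reverse prenylation, in which zerovalent palladium ionises 15 (CO2 loss gives tert-butoxide, which deprotonates the 5-OH), the 5-oxido-4-keto unit binds the prenylpalladium as an O,O-chelate while the single bulky phosphine forces the allyl into the η1 form bound through CH2, and an inner-sphere 3,3′-reductive elimination through a seven-membered transition state joins the dimethyl-substituted allyl terminus to C6 (the only carbon the O-bound metal can reach; C8 is out of range) to give dienone 16, which tautomerises to the phenol; O-allylation is reversible under the catalyst while C–C formation is not, and the closest known reaction types are the aromatic Claisen rearrangement, the inner-sphere palladium-catalysed decarboxylative allylation of enolates and allyl–allyl coupling by 3,3′-reductive elimination, and the palladium-catalysed O-reverse-prenylation of phenols with tert-prenyl carbonates.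

Step 8
Reactants: 18 4-bromophenol
Product: 19 (4-bromophenoxy)tri(propan-2-yl)silane
Conditions: NaH (1.2 equiv), i-Pr3SiCl (1.1 equiv), THF, 0 °C → rt
Reagents that add atoms: chlorotri(propan-2-yl)silane, CC(C)[Si](Cl)(C(C)C)C(C)C
Why: O-silylation of the phenoxide gives a base-stable aryl silyl ether that tolerates the bromine–lithium exchange and is removed with the other silyl groups at the end.

Step 9
Reactants: 19 (4-bromophenoxy)tri(propan-2-yl)silane
Product: 21 {4-[(triisopropylsilyl)oxy]phenyl}boronic acid, via aryllithium 20 (not isolated)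
Conditions: n-BuLi (1.05 equiv), THF, −78 °C; B(Oi-Pr)3 (1.5 equiv), −78 °C → rt; 1 M HCl to pH 5, 0 °C
Reagents that add atoms: n-butyllithium, [Li]CCCC (lithium, in 20 only); triisopropyl borate, CC(C)OB(OC(C)C)OC(C)C (boron); water, O (the two boronic acid oxygens)
Why: Bromine–lithium exchange and trapping of the aryllithium with the borate ester, then mild hydrolysis, is the standard route to arylboronic acids.

Step 10
Reactants: 17 5-hydroxy-6-(2-methylbut-3-en-2-yl)-7-[(triisopropylsilyl)oxy]-4H-chromen-4-one; 21 {4-[(triisopropylsilyl)oxy]phenyl}boronic acid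
Product: 22 (2S)-5-hydroxy-6-(2-methylbut-3-en-2-yl)-7-[(triisopropylsilyl)oxy]-2-{4-[(triisopropylsilyl)oxy]phenyl}-2,3-dihydro-4H-chromen-4-one
Conditions: [Rh(OH)(cod)]2 (1.5 mol%), (S)-6,6′-dimethoxy-2,2′-bis[bis(3,4,5-trifluorophenyl)phosphino]-1,1′-biphenyl (3.3 mol%), 21 (2.0 equiv), toluene/H2O (10:1), 30 °C
Reagents that add atoms: none
Why: Hayashi–Miyaura rhodium-catalysed asymmetric 1,4-addition, in which the aryl–rhodium species (monovalent rhodium) adds across C2=C3 of the hydrogen-bond-activated chromone and water protonates the rhodium enolate faster than it can eliminate the ring oxygen; the electron-poor (S)-bisphosphine selects the enone face and sets C2 as S.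

Step 11
Reactants: 22 (2S)-5-hydroxy-6-(2-methylbut-3-en-2-yl)-7-[(triisopropylsilyl)oxy]-2-{4-[(triisopropylsilyl)oxy]phenyl}-2,3-dihydro-4H-chromen-4-one
Product: 25 (2R,3R)-3,5,7-trihydroxy-2-(4-hydroxyphenyl)-6-(2-methylbut-3-en-2-yl)-2,3-dihydro-4H-chromen-4-one (CNP0527000.1), via bis(trimethylsilyl) enol ether 23 (not isolated), via silylated dihydroflavonol 24 (not isolated)
Conditions: LiN(SiMe3)2 (2.5 equiv), Me3SiCl (3 equiv), THF, −78 °C; dimethyldioxirane (1.1 equiv, in acetone), CH2Cl2, −78 → −30 °C; Bu4NF (5 equiv), AcOH (5 equiv), THF, 0 °C → rt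
Reagents that add atoms: chlorotrimethylsilane, C[Si](C)(C)Cl (Me3Si groups, in 23 and 24 only); dimethyldioxirane, CC1(C)OO1 (the C3 oxygen)
Why: Rubottom oxidation, in which in-situ silylation traps the enolate before it can open ring C, dimethyldioxirane epoxidises the electron-rich silyl enol ether (far faster than the hindered vinyl group) on the face anti to the C2 aryl group so that C3 is set R and trans to C2, and buffered fluoride then removes all four silyl groups without epimerisation.

## Compound list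

1 | resorcinol (benzene-1,3-diol) | Oc1cccc(O)c1 | starting material
2 | 1,3-bis(methoxymethoxy)benzene | COCOc1cccc(OCOC)c1 | intermediate
3 | 2-[3,5-bis(methoxymethoxy)phenyl]-4,4,5,5-tetramethyl-1,3,2-dioxaborolane | COCOc1cc(OCOC)cc(c1)B1OC(C)(C)C(C)(C)O1 | intermediate
4 | 3,5-bis(methoxymethoxy)phenol | COCOc1cc(O)cc(OCOC)c1 | intermediate
5 | [3,5-bis(methoxymethoxy)phenoxy]tri(propan-2-yl)silane | COCOc1cc(OCOC)cc(O[Si](C(C)C)(C(C)C)C(C)C)c1 | intermediate
6 | ethyl vinyl ether (ethoxyethene) | CCOC=C | starting material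
7 | oxalyl chloride | O=C(Cl)C(=O)Cl | starting material
8 | (E)-4-ethoxy-2-oxobut-3-enoyl chloride | CCO/C=C/C(=O)C(Cl)=O | intermediate
9 | (E)-3-ethoxyprop-2-enoyl chloride | CCO/C=C/C(Cl)=O | intermediate
10 | {2,6-bis(methoxymethoxy)-4-[(triisopropylsilyl)oxy]phenyl}lithium | [Li]c1c(OCOC)cc(O[Si](C(C)C)(C(C)C)C(C)C)cc1OCOC | intermediate
11 | chlorido{2,6-bis(methoxymethoxy)-4-[(triisopropylsilyl)oxy]phenyl}zinc | Cl[Zn]c1c(OCOC)cc(O[Si](C(C)C)(C(C)C)C(C)C)cc1OCOC | intermediate
12 | (E)-1-{2,6-bis(methoxymethoxy)-4-[(triisopropylsilyl)oxy]phenyl}-3-ethoxyprop-2-en-1-one | CCO/C=C/C(=O)c1c(OCOC)cc(O[Si](C(C)C)(C(C)C)C(C)C)cc1OCOC | intermediate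
13 | 5-hydroxy-7-[(triisopropylsilyl)oxy]-4H-chromen-4-one | CC(C)[Si](Oc1cc(O)c2C(=O)C=COc2c1)(C(C)C)C(C)C | intermediate
14 | 2-methylbut-3-en-2-ol | C=CC(C)(C)O | starting material
15 | tert-butyl 2-methylbut-3-en-2-yl carbonate | C=CC(C)(C)OC(=O)OC(C)(C)C | intermediate
16 | 6-(2-methylbut-3-en-2-yl)-7-[(triisopropylsilyl)oxy]chromene-4,5(6H)-dione (keto tautomer of 17) | C=CC(C)(C)C1C(=O)C2=C(C=C1O[Si](C(C)C)(C(C)C)C(C)C)OC=CC2=O | intermediate
17 | 5-hydroxy-6-(2-methylbut-3-en-2-yl)-7-[(triisopropylsilyl)oxy]-4H-chromen-4-one | C=CC(C)(C)c1c(O[Si](C(C)C)(C(C)C)C(C)C)cc2OC=CC(=O)c2c1O | intermediate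
18 | 4-bromophenol | Oc1ccc(Br)cc1 | starting material
19 | (4-bromophenoxy)tri(propan-2-yl)silane | CC(C)[Si](Oc1ccc(Br)cc1)(C(C)C)C(C)C | intermediate
20 | {4-[(triisopropylsilyl)oxy]phenyl}lithium | [Li]c1ccc(O[Si](C(C)C)(C(C)C)C(C)C)cc1 | intermediate
21 | {4-[(triisopropylsilyl)oxy]phenyl}boronic acid | CC(C)[Si](Oc1ccc(cc1)B(O)O)(C(C)C)C(C)C | intermediate
22 | (2S)-5-hydroxy-6-(2-methylbut-3-en-2-yl)-7-[(triisopropylsilyl)oxy]-2-{4-[(triisopropylsilyl)oxy]phenyl}-2,3-dihydro-4H-chromen-4-one | C=CC(C)(C)c1c(O[Si](C(C)C)(C(C)C)C(C)C)cc2c(c1O)C(=O)C[C@@H](c1ccc(O[Si](C(C)C)(C(C)C)C(C)C)cc1)O2 | intermediate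
23 | (2S)-6-(2-methylbut-3-en-2-yl)-7-[(triisopropylsilyl)oxy]-2-{4-[(triisopropylsilyl)oxy]phenyl}-4,5-bis[(trimethylsilyl)oxy]-2H-chromene | C=CC(C)(C)c1c(O[Si](C(C)C)(C(C)C)C(C)C)cc2c(c1O[Si](C)(C)C)C(O[Si](C)(C)C)=C[C@@H](c1ccc(O[Si](C(C)C)(C(C)C)C(C)C)cc1)O2 | intermediate
24 | (2R,3R)-6-(2-methylbut-3-en-2-yl)-7-[(triisopropylsilyl)oxy]-2-{4-[(triisopropylsilyl)oxy]phenyl}-3,5-bis[(trimethylsilyl)oxy]-2,3-dihydro-4H-chromen-4-one | C=CC(C)(C)c1c(O[Si](C(C)C)(C(C)C)C(C)C)cc2c(c1O[Si](C)(C)C)C(=O)[C@H](O[Si](C)(C)C)[C@@H](c1ccc(O[Si](C(C)C)(C(C)C)C(C)C)cc1)O2 | intermediate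
25 | (2R,3R)-3,5,7-trihydroxy-2-(4-hydroxyphenyl)-6-(2-methylbut-3-en-2-yl)-2,3-dihydro-4H-chromen-4-one | C=CC(C)(C)c1c(O)cc2c(c1O)C(=O)[C@H](O)[C@@H](c1ccc(O)cc1)O2 | target

## Step count and risks

Total step count: 11. Longest linear sequence: 7 (steps 1, 2, 3, 5, 7, 10, 11, from resorcinol).

Steps most likely to fail:

Step 7 (the new reaction). It may give O-prenyl ethers, linear prenylation at C8 by an outer-sphere path, or only isoprene by β-hydride loss. The fallback is known chemistry and sets out from 13. Mitsunobu etherification of the 5-OH with 3-methylbut-2-en-1-ol (PPh3, diisopropyl azodicarboxylate, THF) gives 5-[(3-methylbut-2-en-1-yl)oxy]-7-[(triisopropylsilyl)oxy]-4H-chromen-4-one F1. Heating F1 in N,N-diethylaniline at 180 °C brings about the aromatic Claisen rearrangement through the same dienone 16 and comes back to the route at 17; the 8-prenyl isomer from a further Cope shift is the known by-product to separate.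

Step 10. The free, chelating 5-OH can tie up rhodium, the acceptor is electron-rich, and any elimination of the ring oxygen from the enolate would cost enantiopurity and could re-close to the 8-substituted isomer. The fallback sets out from 17 and gives up asymmetric catalysis for a stoichiometric organometallic addition plus resolution. The Grignard reagent bromo{4-[(triisopropylsilyl)oxy]phenyl}magnesium F2 is made from 19 and Mg in THF (3 equiv; the first is spent on the 5-OH). It is added under CuBr·SMe2 catalysis at −40 °C to give racemic 5-hydroxy-6-(2-methylbut-3-en-2-yl)-7-[(triisopropylsilyl)oxy]-2-{4-[(triisopropylsilyl)oxy]phenyl}-2,3-dihydro-4H-chromen-4-one F3. Preparative supercritical-fluid chromatography on a chiral stationary phase separates the (2S) enantiomer, which is 22.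

Step 5. Three events run in one pot, the arylzinc is flanked by two ortho substituents, and the acid chloride is sensitive. The fallback sets out from 5 and builds the three-carbon unit in two pieces instead of one. Lithiation as before and quenching with N-methoxy-N-methylacetamide gives 1-{2,6-bis(methoxymethoxy)-4-[(triisopropylsilyl)oxy]phenyl}ethan-1-one F4. Condensation with N,N-dimethylformamide dimethyl acetal at 100 °C gives (E)-1-{2,6-bis(methoxymethoxy)-4-[(triisopropylsilyl)oxy]phenyl}-3-(dimethylamino)prop-2-en-1-one F5. Methanolic HCl at 40 °C removes both MOM groups and closes ring C with loss of dimethylamine, coming back to the route at 13.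

## Further compounds

F1 | step 7 | 5-[(3-methylbut-2-en-1-yl)oxy]-7-[(triisopropylsilyl)oxy]-4H-chromen-4-one | CC(C)=CCOc1cc(O[Si](C(C)C)(C(C)C)C(C)C)cc2OC=CC(=O)c12
F2 | step 10 | bromo{4-[(triisopropylsilyl)oxy]phenyl}magnesium | Br[Mg]c1ccc(O[Si](C(C)C)(C(C)C)C(C)C)cc1
F3 | step 10 | racemic 5-hydroxy-6-(2-methylbut-3-en-2-yl)-7-[(triisopropylsilyl)oxy]-2-{4-[(triisopropylsilyl)oxy]phenyl}-2,3-dihydro-4H-chromen-4-one | C=CC(C)(C)c1c(O[Si](C(C)C)(C(C)C)C(C)C)cc2c(c1O)C(=O)CC(c1ccc(O[Si](C(C)C)(C(C)C)C(C)C)cc1)O2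
F4 | step 5 | 1-{2,6-bis(methoxymethoxy)-4-[(triisopropylsilyl)oxy]phenyl}ethan-1-one | CC(=O)c1c(OCOC)cc(O[Si](C(C)C)(C(C)C)C(C)C)cc1OCOC
F5 | step 5 | (E)-1-{2,6-bis(methoxymethoxy)-4-[(triisopropylsilyl)oxy]phenyl}-3-(dimethylamino)prop-2-en-1-one | CN(C)/C=C/C(=O)c1c(OCOC)cc(O[Si](C(C)C)(C(C)C)C(C)C)cc1OCOC
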